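**Retrosynthetic overview**

1. The ring C1–C6 carries oxygen at C1 and C4 (para) and the side chain at C5 (ortho to C4), so it is a dearomatised 2-alkyl-hydroquinone and can be carried as an inert 4-methoxyphenol ether until after the fragment union.
2. The side-chain bond C6′–C7′ joins a plain primary carbon (C6′) to the allylic CH2 (C7′) of the (Z)-C8′=C9′ olefin; C7′–C8′=C9′ is therefore the endo-allyl anion of undec-1-ene, which is alkylated by a primary bromide Ar–(CH2)6–Br.
3. The bromide comes from ortho-lithiation of MOM-protected 4-methoxyphenol and 1,6-dibromohexane.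
4. After the union: PhI(OAc)2/MeOH dearomatisation to the quinone monoketal, CBS reduction (sets C4), OH-directed epoxidation of the alkyl-bearing ring olefin, ketal hydrolysis, and SmI2 opening of the oxirane α to the ketone (sets the C5 tertiary alcohol cis to C4–OH).
5. Rings: none is closed; the six-membered carbocycle is the benzene ring of 4-methoxyphenol, and a temporary oxirane is formed in step 7 and opened in step 9.

Key step: step 3

Remark: the SMILES is read as (4R,5S)-4,5-dihydroxy-5-[(8Z)-heptadec-8-en-1-yl]cyclohex-2-en-1-one, a cis-diol; ring atoms are C1–C6 (C1 = carbonyl), side-chain atoms C1′–C17′ counted from the ring.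

**Route**

Step 1
Reactants: 1 4-methoxyphenol
Product: 3 1-methoxy-4-(methoxymethoxy)benzene, via sodium 4-methoxyphenolate 2 (not isolated)
Conditions: NaH, THF, 0 °C; then MOMCl, 0 °C → rt
Reagents that add atoms: chloromethyl methyl ether (MOMCl), COCCl
Why: Williamson-type O-alkylation of the phenolate gives the MOM acetal, which protects the phenol against the carbanions of steps 2 and 3 and serves as the ortho-director in step 2; no stereocentre is formed.

Step 2
Reactants: 3 1-methoxy-4-(methoxymethoxy)benzene; 4 1,6-dibromohexane
Product: 6 2-(6-bromohexyl)-4-methoxy-1-(methoxymethoxy)benzene, via aryllithium 5 (not isolated)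
Conditions: n-BuLi, TMEDA, THF, 0 °C; then added to 4 (4 equiv), THF, −78 °C → rt
Reagents that add atoms: none
Why: Directed ortho-metalation: the OMOM group chelates lithium and directs deprotonation to its own ortho position rather than ortho to OMe, and the aryllithium displaces one bromide of the excess dibromide by SN2, the excess suppressing double arylation; no stereocentre is formed.

Step 3
Reactants: 6 2-(6-bromohexyl)-4-methoxy-1-(methoxymethoxy)benzene; 7 undec-1-ene
Product: 9 2-[(8Z)-heptadec-8-en-1-yl]-4-methoxy-1-(methoxymethoxy)benzene, via (Z)-undec-2-enylpotassium 8 (not isolated)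
Conditions: 7 (3 equiv), n-BuLi, KOt-Bu (Schlosser base), THF, −50 °C, 12 h; then 6, THF, −78 → −40 °C
Reagents that add atoms: none
Why: The superbase removes an allylic C3–H of undec-1-ene to give the delocalised undec-2-enylpotassium 8, whose endo (Z) torsional isomer is the thermodynamically preferred form of 2-alkenylpotassium species; its unsubstituted terminus (the former C1) displaces bromide from the primary carbon of 6 by SN2, so the C6′–C7′ bond, the 1,3-shift of the double bond to C8′=C9′ and its Z geometry all arise in one operation from a commodity α-olefin. The closest known reaction type is the superbase metalation of 1-alkenes followed by stereoretentive trapping of the endo-allylpotassium with primary alkyl halides, oxiranes or fluoroborates. No ring is closed and no stereocentre is formed; the only stereo-element created is the Z double bond, set by the endo preference of the allyl anion and kept because torsional isomerisation is slow at −78 °C. The step needs attack through the CH2 terminus rather than the octyl-bearing terminus, Z over E, and substitution over elimination: the first is secured by the steric difference between the two allyl termini towards a primary halide, the second by letting the metalated olefin equilibrate at −50 °C before the bromide is added, the third by the unbranched primary bromide and the low temperature. The ring is present as a MOM-protected 4-methoxyphenol, which offers no electrophilic site and no proton acidic enough to compete under these conditions.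

Step 4
Reactants: 9 2-[(8Z)-heptadec-8-en-1-yl]-4-methoxy-1-(methoxymethoxy)benzene
Product: 10 2-[(8Z)-heptadec-8-en-1-yl]-4-methoxyphenol
Conditions: HCl (cat.), MeOH, 45 °C
Reagents that add atoms: none
Why: Acid-catalysed transacetalisation (MOM cleavage) releases the phenol while the aryl methyl ether and the isolated Z-olefin are inert to dilute HCl in methanol; no stereocentre is formed.

Step 5
Reactants: 10 2-[(8Z)-heptadec-8-en-1-yl]-4-methoxyphenol
Product: 11 2-[(8Z)-heptadec-8-en-1-yl]-4,4-dimethoxycyclohexa-2,5-dien-1-one
Conditions: PhI(OAc)2, MeOH, 0 °C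
Reagents that add atoms: methanol, CO
Why: Hypervalent-iodine oxidative dearomatisation of a para-methoxyphenol (quinone monoketal synthesis): methanol attacks the activated phenol at the methoxy-bearing para carbon, which fixes the carbonyl next to the alkyl-bearing carbon, and phenol oxidation is far faster than any reaction of the reagent with the isolated chain olefin; no stereocentre is formed.

Step 6
Reactants: 11 2-[(8Z)-heptadec-8-en-1-yl]-4,4-dimethoxycyclohexa-2,5-dien-1-one
Product: 13 (1R)-2-[(8Z)-heptadec-8-en-1-yl]-4,4-dimethoxycyclohexa-2,5-dien-1-ol, via O-catecholboryl ether 12 (not isolated)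
Conditions: (S)-Me-CBS (0.2 equiv), catecholborane, toluene, −78 °C; then MeOH, cold aq. NaOH work-up
Reagents that add atoms: none
Why: CBS reduction: the ketone binds the catalyst boron anti to its bulkier flank, here the alkyl-substituted arm C(R)=CH versus the unsubstituted CH=CH arm, so the (S)-catalyst should deliver hydride to the Si face of C1 and set the (1R)-carbinol (the later C4 of the target), while catecholborane at −78 °C gives only 1,2-reduction and does not hydroborate the chain olefin.

Step 7
Reactants: 13 (1R)-2-[(8Z)-heptadec-8-en-1-yl]-4,4-dimethoxycyclohexa-2,5-dien-1-ol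
Product: 14 (1R,2R,6R)-1-[(8Z)-heptadec-8-en-1-yl]-5,5-dimethoxy-7-oxabicyclo[4.1.0]hept-3-en-2-ol
Conditions: VO(acac)2 (5 mol%), t-BuOOH (1.1 equiv), 2,6-lutidine (cat.), CH2Cl2, 0 °C
Reagents that add atoms: tert-butyl hydroperoxide, CC(C)(C)OO
Why: Hydroxyl-directed vanadium-catalysed epoxidation: the vanadate ester of the C1 hydroxyl delivers the peroxide oxygen to its own face of the ring and to the more nucleophilic trisubstituted C2=C3 olefin rather than the disubstituted C5=C6 olefin or the unbound chain olefin, so both oxirane stereocentres are set cis to the carbinol oxygen by substrate control.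

Step 8
Reactants: 14 (1R,2R,6R)-1-[(8Z)-heptadec-8-en-1-yl]-5,5-dimethoxy-7-oxabicyclo[4.1.0]hept-3-en-2-ol
Product: 15 (1R,5R,6R)-6-[(8Z)-heptadec-8-en-1-yl]-5-hydroxy-7-oxabicyclo[4.1.0]hept-3-en-2-one
Conditions: Montmorillonite K10, wet CH2Cl2, rt
Reagents that add atoms: water, O
Why: Mild acid hydrolysis of the dimethyl ketal via its oxocarbenium ion unveils the enone, the ketal ionising more readily than the oxirane or carbinol C–O bonds, which are deactivated by their oxygen neighbours, and with the oxirane in place the hydroxy enone cannot tautomerise to a phenol; no stereocentre is formed or touched.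

Step 9
Reactants: 15 (1R,5R,6R)-6-[(8Z)-heptadec-8-en-1-yl]-5-hydroxy-7-oxabicyclo[4.1.0]hept-3-en-2-one
Product: 16 (4R,5S)-4,5-dihydroxy-5-[(8Z)-heptadec-8-en-1-yl]cyclohex-2-en-1-one
Conditions: SmI2 (2.5 equiv), THF/MeOH, −90 °C; pH 7 buffer
Reagents that add atoms: none
Why: Samarium diiodide reduction of an α,β-epoxy ketone to the β-hydroxy ketone: the ketyl fragments the Cα–O bond (C6–O, target numbering) while the oxygen stays on the quaternary carbon, so C5 keeps its configuration with the new tertiary hydroxyl cis to the C4 hydroxyl, and methanol protonates the samarium enolate at −90 °C before β-elimination, the enone and the isolated olefin being inert without HMPA.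

**Compound list**

1 | 4-methoxyphenol | COc1ccc(O)cc1 | starting material
2 | sodium 4-methoxyphenolate | COc1ccc([O-])cc1.[Na+] | intermediate (not isolated)
3 | 1-methoxy-4-(methoxymethoxy)benzene | COCOc1ccc(OC)cc1 | intermediate
4 | 1,6-dibromohexane | BrCCCCCCBr | starting material
5 | [5-methoxy-2-(methoxymethoxy)phenyl]lithium | COCOc1ccc(OC)cc1[Li] | intermediate (not isolated)
6 | 2-(6-bromohexyl)-4-methoxy-1-(methoxymethoxy)benzene | COCOc1ccc(OC)cc1CCCCCCBr | intermediate
7 | undec-1-ene | C=CCCCCCCCCC | starting material
8 | (2Z)-undec-2-en-1-ylpotassium | CCCCCCCC/C=C\C[K] | intermediate (not isolated)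
9 | 2-[(8Z)-heptadec-8-en-1-yl]-4-methoxy-1-(methoxymethoxy)benzene | COCOc1ccc(OC)cc1CCCCCCC/C=C\CCCCCCCC | intermediate
10 | 2-[(8Z)-heptadec-8-en-1-yl]-4-methoxyphenol | COc1ccc(O)c(CCCCCCC/C=C\CCCCCCCC)c1 | intermediate
11 | 2-[(8Z)-heptadec-8-en-1-yl]-4,4-dimethoxycyclohexa-2,5-dien-1-one | COC1(OC)C=CC(=O)C(CCCCCCC/C=C\CCCCCCCC)=C1 | intermediate
12 | 2-{[(1R)-2-[(8Z)-heptadec-8-en-1-yl]-4,4-dimethoxycyclohexa-2,5-dien-1-yl]oxy}-1,3,2-benzodioxaborole | CCCCCCCC/C=C\CCCCCCCC1=CC(OC)(OC)C=C[C@H]1OB2Oc3ccccc3O2 | intermediate (not isolated)
13 | (1R)-2-[(8Z)-heptadec-8-en-1-yl]-4,4-dimethoxycyclohexa-2,5-dien-1-ol | CCCCCCCC/C=C\CCCCCCCC1=CC(OC)(OC)C=C[C@H]1O | intermediate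
14 | (1R,2R,6R)-1-[(8Z)-heptadec-8-en-1-yl]-5,5-dimethoxy-7-oxabicyclo[4.1.0]hept-3-en-2-ol (oxirane cis to OH) | O[C@@H]1C=CC(OC)(OC)[C@@H]2O[C@]12CCCCCCC/C=C\CCCCCCCC | intermediate
15 | (1R,5R,6R)-6-[(8Z)-heptadec-8-en-1-yl]-5-hydroxy-7-oxabicyclo[4.1.0]hept-3-en-2-one (oxirane cis to OH) | O[C@@H]1C=CC(=O)[C@@H]2O[C@]12CCCCCCC/C=C\CCCCCCCC | intermediate
16 | (4R,5S)-4,5-dihydroxy-5-[(8Z)-heptadec-8-en-1-yl]cyclohex-2-en-1-one | CCCCCCCC/C=C\CCCCCCC[C@]1(O)CC(=O)C=C[C@H]1O | target

**Step count**

Total step count: 9. Longest linear sequence: 9 steps (1 → 16); undec-1-ene and 1,6-dibromohexane enter as purchased materials.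

**Steps most likely to fail**

Step 3. What may go wrong: alkylation through the octyl-bearing allyl terminus (branched regioisomer), incomplete endo/exo equilibration or torsional leakage giving some E-olefin, and elimination or metal–halogen exchange on the bromide by the very basic carbanion. Minor isomers would have to be removed from 9 by argentation chromatography. The fallback reverses the polarity and presets the Z geometry by semihydrogenation; it sets out from 6 and returns at 9. Bromide 6 is converted with magnesium in THF into {6-[5-methoxy-2-(methoxymethoxy)phenyl]hexyl}magnesium bromide F1. In parallel, commercial undec-2-yn-1-ol is hydrogenated over Lindlar catalyst with quinoline to (2Z)-undec-2-en-1-ol F2, which is converted with PBr3 in Et2O at −10 °C into (2Z)-1-bromoundec-2-ene F3. Copper-catalysed coupling of F1 with F3 (Li2CuCl4 cat., THF, −78 → 0 °C), an SN2-selective allylic substitution that keeps the olefin geometry, should give 9.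

Step 6. What may go wrong: weak facial discrimination by the oxazaborolidine because both flanks of the carbonyl are sp2 carbons, and acid-triggered loss of methanol with re-aromatisation of the doubly allylic alcohol during work-up. The fallback replaces catalyst control by enzymatic resolution; it sets out from 11 and returns at 13. Luche reduction of 11 (NaBH4, CeCl3·7H2O, MeOH, −78 °C) gives the racemic dienol F4. Lipase-catalysed acylation (Burkholderia cepacia lipase or CAL-B, vinyl acetate, MTBE, rt) should, by the empirical rule for secondary alcohols, acylate the (R)-enantiomer to the (1R)-acetate F5 and leave the (1S)-dienol F6. After separation, F5 is deacetylated (K2CO3, MeOH, 0 °C) to 13. F6 can be re-oxidised with MnO2 to 11 and recycled. The configuration of 13 would be confirmed by Mosher ester analysis.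

Step 7. What may go wrong: Lewis-acid-induced ionisation of the ketal and re-aromatisation of the dienol under the vanadium/peroxide conditions, competing oxygen transfer to the unsubstituted ring olefin, and over-oxidation. The fallback delivers the oxygen intramolecularly under basic conditions by iodocarbonate cyclisation; it sets out from 13 and returns at 14. Dienol 13 is deprotonated (n-BuLi, THF, −78 °C) and carboxylated with CO2 to the lithium carbonate F7. Iodine then induces cyclisation to the cis-fused cyclic iodocarbonate F8: the carbonate oxygen adds to the alkyl-bearing C2 on the face of the C1 oxygen, with iodine anti at C3. Methanolysis of F8 (K2CO3, MeOH, 0 °C) frees the C2 alkoxide, which displaces iodide with inversion and should give oxirane 14 cis to the hydroxyl. Iodine adds only reversibly to the chain olefin.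

**Further compounds**

F1 | step 3 | {6-[5-methoxy-2-(methoxymethoxy)phenyl]hexyl}magnesium bromide | COCOc1ccc(OC)cc1CCCCCC[Mg]Br
F2 | step 3 | (2Z)-undec-2-en-1-ol | CCCCCCCC/C=C\CO
F3 | step 3 | (2Z)-1-bromoundec-2-ene | CCCCCCCC/C=C\CBr
F4 | step 6 | rac-2-[(8Z)-heptadec-8-en-1-yl]-4,4-dimethoxycyclohexa-2,5-dien-1-ol | CCCCCCCC/C=C\CCCCCCCC1=CC(OC)(OC)C=CC1O
F5 | step 6 | (1R)-2-[(8Z)-heptadec-8-en-1-yl]-4,4-dimethoxycyclohexa-2,5-dien-1-yl acetate | CCCCCCCC/C=C\CCCCCCCC1=CC(OC)(OC)C=C[C@H]1OC(C)=O
F6 | step 6 | (1S)-2-[(8Z)-heptadec-8-en-1-yl]-4,4-dimethoxycyclohexa-2,5-dien-1-ol | CCCCCCCC/C=C\CCCCCCCC1=CC(OC)(OC)C=C[C@@H]1O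
F7 | step 7 | lithium (1R)-2-[(8Z)-heptadec-8-en-1-yl]-4,4-dimethoxycyclohexa-2,5-dien-1-yl carbonate | CCCCCCCC/C=C\CCCCCCCC1=CC(OC)(OC)C=C[C@H]1OC(=O)[O-].[Li+]
F8 | step 7 | 7a-[(8Z)-heptadec-8-en-1-yl]-7-iodo-6,6-dimethoxy-3a,6,7,7a-tetrahydro-1,3-benzodioxol-2-one (cis-fused carbonate, iodine trans to the carbonate oxygens) | O=C1O[C@@H]2C=CC(OC)(OC)[C@@H](I)[C@]2(CCCCCCC/C=C\CCCCCCCC)O1
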